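Plicatic acid is cut at the C2–C3 bond of its carbocycle (C1–C2–C3–C4–C4a–C8a), read as an aldol bond between the α-carbon of a carboxylic acid and a ketone. The key step exploits the cis β-hydroxy acid made up of the C2 carboxyl and the C3 hydroxyl: a nucleophile-catalysed aldol lactonisation closes the six-membered ring and a temporary cis-fused β-lactone in one operation. Its precursor is an open-chain 3,3-diarylpropanoic acid whose ring A carries an ortho 3-(benzyloxy)-2-oxopropyl chain; the C1 diarylmethine centre, set by rhodium-catalysed asymmetric arylation, directs C2, and the lactone fixes C3. Retentive hydroxylation of the lactone enolate then gives the trans-diol.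

Key step: step 12

Remark: locants C1–C4, C4a, C8a and "ring A" follow the tetralin numbering of the target throughout; the sense of induction in step 9 is assumed to follow the usual model for (E)-enoates (aryl delivered to the C2-re face of the acrylate with (R)-BINAP).

Step 1
Reactants: 1 2-bromo-5-hydroxy-4-methoxybenzaldehyde
Product: 2 5-(benzyloxy)-2-bromo-4-methoxybenzaldehyde
Conditions: BnBr, K2CO3, DMF, 25 °C
Reagents that add atoms: benzyl bromide BrCc1ccccc1
Why: Williamson ether synthesis, in which the phenoxide is O-benzylated while the aldehyde and the aryl bromide stay inert.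

Step 2
Reactants: 2 5-(benzyloxy)-2-bromo-4-methoxybenzaldehyde
Product: 3 methyl (2E)-3-[5-(benzyloxy)-2-bromo-4-methoxyphenyl]prop-2-enoate
Conditions: Ph3P=CHCO2Me, toluene, 90 °C
Reagents that add atoms: methyl (triphenylphosphoranylidene)acetate COC(=O)C=P(c1ccccc1)(c1ccccc1)c1ccccc1
Why: Wittig olefination with a stabilised ylide, which should give the (E)-enoate selectively.

Step 3
Reactants: 4 3-chloro-2-(chloromethyl)prop-1-ene
Product: 5 ({[2-(chloromethyl)prop-2-en-1-yl]oxy}methyl)benzene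
Conditions: BnOH, NaH, THF, 0 to 25 °C, 4 in threefold excess
Reagents that add atoms: benzyl alcohol OCc1ccccc1
Why: Williamson ether synthesis (SN2 at an allylic chloride), kept at mono-substitution by the excess of the symmetric dichloride.

Step 4
Reactants: 5 ({[2-(chloromethyl)prop-2-en-1-yl]oxy}methyl)benzene
Product: 6 2-{2-[(benzyloxy)methyl]prop-2-en-1-yl}-4,4,5,5-tetramethyl-1,3,2-dioxaborolane
Conditions: B2pin2, Pd2(dba)3 (2.5 mol %), THF, 60 °C
Reagents that add atoms: bis(pinacolato)diboron CC1(C)OB(OC1(C)C)B1OC(C)(C)C(C)(C)O1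
Why: Palladium-catalysed Miyaura-type borylation of an allylic chloride through a π-allylpalladium intermediate, free of regiochemical issues because the two allyl termini are equivalent.

Step 5
Reactants: 3 methyl (2E)-3-[5-(benzyloxy)-2-bromo-4-methoxyphenyl]prop-2-enoate; 6 2-{2-[(benzyloxy)methyl]prop-2-en-1-yl}-4,4,5,5-tetramethyl-1,3,2-dioxaborolane
Product: 7 methyl (2E)-3-[5-(benzyloxy)-2-{2-[(benzyloxy)methyl]prop-2-en-1-yl}-4-methoxyphenyl]prop-2-enoate
Conditions: Pd(PPh3)4 (5 mol %), CsF, THF, 70 °C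
Reagents that add atoms: none
Why: Suzuki–Miyaura allyl–aryl cross-coupling, in which fluoride activates the allylboronate, α- and γ-transfer give the same product, and the enoate is untouched (the aldehyde is already olefinated, so allylboration cannot interfere).

Step 6
Reactants: 8 5-bromo-2-hydroxy-3-methoxybenzaldehyde
Product: 10 5-bromo-3-methoxybenzene-1,2-diol, via aryl formate 9 (not isolated)
Conditions: 30% H2O2, aq NaOH, 0 to 25 °C; then aq HCl
Reagents that add atoms: hydrogen peroxide OO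
Why: Dakin oxidation, in which hydroperoxide adds to the ortho-hydroxybenzaldehyde, aryl migration gives formate 9, and hydroxide cleaves it to the catechol.

Step 7
Reactants: 10 5-bromo-3-methoxybenzene-1,2-diol
Product: 11 1,2-bis(benzyloxy)-5-bromo-3-methoxybenzene
Conditions: BnBr (2.4 equiv), K2CO3, DMF, 60 °C
Reagents that add atoms: benzyl bromide BrCc1ccccc1
Why: Double Williamson ether synthesis of the catechol, done directly on the crude, air-sensitive diol.

Step 8
Reactants: 11 1,2-bis(benzyloxy)-5-bromo-3-methoxybenzene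
Product: 12 2-[3,4-bis(benzyloxy)-5-methoxyphenyl]-4,4,5,5-tetramethyl-1,3,2-dioxaborolane
Conditions: B2pin2, Pd(dppf)Cl2 (3 mol %), KOAc, 1,4-dioxane, 90 °C
Reagents that add atoms: bis(pinacolato)diboron CC1(C)OB(OC1(C)C)B1OC(C)(C)C(C)(C)O1
Why: Miyaura borylation of the aryl bromide (oxidative addition, acetate-assisted transmetalation, reductive elimination), which the benzyl ethers tolerate.

Step 9
Reactants: 7 methyl (2E)-3-[5-(benzyloxy)-2-{2-[(benzyloxy)methyl]prop-2-en-1-yl}-4-methoxyphenyl]prop-2-enoate; 12 2-[3,4-bis(benzyloxy)-5-methoxyphenyl]-4,4,5,5-tetramethyl-1,3,2-dioxaborolane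
Product: 13 methyl (3S)-3-[5-(benzyloxy)-2-{2-[(benzyloxy)methyl]prop-2-en-1-yl}-4-methoxyphenyl]-3-[3,4-bis(benzyloxy)-5-methoxyphenyl]propanoate
Conditions: Rh(acac)(C2H4)2 (3 mol %), (R)-BINAP (3.3 mol %), 12 (2 equiv), 1,4-dioxane/H2O 10:1, 100 °C
Reagents that add atoms: none
Why: Hayashi–Miyaura rhodium-catalysed asymmetric 1,4-addition, in which the aryl–rhodium species bearing (R)-BINAP inserts the (E)-enoate on its C2-re face and water protonates the rhodium enolate, so the future C1 is set as S while the isolated 1,1-disubstituted alkene does not insert.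

Step 10
Reactants: 13 methyl (3S)-3-[5-(benzyloxy)-2-{2-[(benzyloxy)methyl]prop-2-en-1-yl}-4-methoxyphenyl]-3-[3,4-bis(benzyloxy)-5-methoxyphenyl]propanoate
Product: 14 (3S)-3-[5-(benzyloxy)-2-{2-[(benzyloxy)methyl]prop-2-en-1-yl}-4-methoxyphenyl]-3-[3,4-bis(benzyloxy)-5-methoxyphenyl]propanoic acid
Conditions: LiOH·H2O, THF/MeOH/H2O 3:1:1, 25 °C; then 1 M HCl
Reagents that add atoms: lithium hydroxide [Li+].[OH-]
Why: Saponification of the methyl ester by acyl substitution, done before the ketone is unmasked so that no enolisable ketone meets base, and harmless to the non-acidic diarylmethine centre.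

Step 11
Reactants: 14 (3S)-3-[5-(benzyloxy)-2-{2-[(benzyloxy)methyl]prop-2-en-1-yl}-4-methoxyphenyl]-3-[3,4-bis(benzyloxy)-5-methoxyphenyl]propanoic acid
Product: 16 (3S)-3-{5-(benzyloxy)-2-[3-(benzyloxy)-2-oxopropyl]-4-methoxyphenyl}-3-[3,4-bis(benzyloxy)-5-methoxyphenyl]propanoic acid, via diol 15 (not isolated)
Conditions: OsO4 (2 mol %), NaIO4 (4 equiv), 2,6-lutidine, 1,4-dioxane/H2O 3:1, 25 °C
Reagents that add atoms: osmium tetroxide O=[Os](=O)(=O)=O; sodium periodate [Na+].[O-]I(=O)(=O)=O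
Why: Lemieux–Johnson oxidation, in which OsO4 dihydroxylates the only alkene to diol 15 and periodate cleaves it to the ketone and formaldehyde, 2,6-lutidine suppressing over-oxidation and the electron-rich arenes being left alone.

Step 12
Reactants: 16 (3S)-3-{5-(benzyloxy)-2-[3-(benzyloxy)-2-oxopropyl]-4-methoxyphenyl}-3-[3,4-bis(benzyloxy)-5-methoxyphenyl]propanoic acid
Product: 19 (1S,2R,3S)-configured cis-fused β-lactone of 7-(benzyloxy)-1-[3,4-bis(benzyloxy)-5-methoxyphenyl]-3-[(benzyloxy)methyl]-3-hydroxy-6-methoxy-1,2,3,4-tetrahydronaphthalene-2-carboxylic acid (2-carboxyl closed onto the 3-oxygen), via mixed anhydride 17 (not isolated), via ammonium enolate 18 (not isolated)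
Conditions: TsCl (1.3 equiv), i-Pr2NEt (4 equiv), LiCl (1 equiv), 4-pyrrolidinopyridine (1.5 equiv), CH2Cl2 (0.02 M), 23 °C, slow addition of 16 over 6 h
Reagents that add atoms: none
Why: TsCl turns the acid into mixed anhydride 17, 4-pyrrolidinopyridine converts it into an N-acylpyridinium ion, i-Pr2NEt removes its C2 proton to give ammonium enolate 18, this adds to the C3 ketone (C2–C3 bond), and the aldolate oxygen then displaces the pyridine from the acyl carbon. The closest known reaction type is the nucleophile-catalysed aldol lactonisation of keto acids to carbocycle-fused β-lactones. The carbocycle C1–C2–C3–C4–C4a–C8a closes by a 6-(enolexo)-exo-trig aldol addition and the oxetanone by a 4-exo-trig acyl substitution. C2 is controlled by C1: A(1,3) strain holds C1–H in the enolate plane, ring A carries the ketone to one enolate face and the pendant aryl group covers the other, so the new bond forms anti to that aryl group and the acyl carbon ends trans to it. C3 is controlled by ring strain: the aldol addition is reversible and only the aldolate with its oxygen cis to the acyl carbon can close to the cis-fused lactone, which then also locks C2 against epimerisation. The step needs enolisation at C2 instead of at the benzylic C4 (secured by the much higher acidity of the acylpyridinium α-proton) and ring closure instead of oligomerisation (secured by the ortho disposition of the two chains on ring A and by slow addition at high dilution).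

Step 13
Reactants: 19 (1S,2R,3S)-configured cis-fused β-lactone of 7-(benzyloxy)-1-[3,4-bis(benzyloxy)-5-methoxyphenyl]-3-[(benzyloxy)methyl]-3-hydroxy-6-methoxy-1,2,3,4-tetrahydronaphthalene-2-carboxylic acid
Product: 21 (1S,2S,3R)-configured cis-fused β-lactone of 7-(benzyloxy)-1-[3,4-bis(benzyloxy)-5-methoxyphenyl]-3-[(benzyloxy)methyl]-2,3-dihydroxy-6-methoxy-1,2,3,4-tetrahydronaphthalene-2-carboxylic acid (2-carboxyl closed onto the 3-oxygen), via potassium enolate 20 (not isolated)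
Conditions: KHMDS (1.2 equiv), THF, −78 °C; then 2-(phenylsulfonyl)-3-phenyloxaziridine, −78 °C; AcOH quench at −78 °C
Reagents that add atoms: 2-(phenylsulfonyl)-3-phenyloxaziridine O=S(=O)(c1ccccc1)N1OC1c1ccccc1
Why: Davis oxidation of a β-lactone enolate, in which planar enolate 20 can take up oxygen only on the convex face that keeps the oxetanone cis-fused, so the hydroxyl replaces the C2 hydrogen with retention and ends trans to the C3 oxygen and cis to the C1 aryl group.

Step 14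
Reactants: 21 (1S,2S,3R)-configured cis-fused β-lactone of 7-(benzyloxy)-1-[3,4-bis(benzyloxy)-5-methoxyphenyl]-3-[(benzyloxy)methyl]-2,3-dihydroxy-6-methoxy-1,2,3,4-tetrahydronaphthalene-2-carboxylic acid
Product: 22 (1S,2S,3R)-7-(benzyloxy)-1-[3,4-bis(benzyloxy)-5-methoxyphenyl]-3-[(benzyloxy)methyl]-2,3-dihydroxy-6-methoxy-1,2,3,4-tetrahydronaphthalene-2-carboxylic acid
Conditions: LiOH (3 equiv), THF/H2O 3:1, 0 °C; then aq HCl to pH 3
Reagents that add atoms: lithium hydroxide [Li+].[OH-]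
Why: Hydrolysis of the strained β-lactone by acyl–oxygen cleavage (hydroxide attacks the carbonyl, not the tertiary C3), which frees the C2 carboxylic acid and the C3 hydroxyl with retention at both centres.

Step 15
Reactants: 22 (1S,2S,3R)-7-(benzyloxy)-1-[3,4-bis(benzyloxy)-5-methoxyphenyl]-3-[(benzyloxy)methyl]-2,3-dihydroxy-6-methoxy-1,2,3,4-tetrahydronaphthalene-2-carboxylic acid
Product: 23 plicatic acid, (1S,2S,3R)-1-(3,4-dihydroxy-5-methoxyphenyl)-2,3,7-trihydroxy-3-(hydroxymethyl)-6-methoxy-1,2,3,4-tetrahydronaphthalene-2-carboxylic acid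
Conditions: H2 (1 atm), 10% Pd/C, MeOH/EtOAc, 25 °C
Reagents that add atoms: none
Why: Catalytic hydrogenolysis of the four benzyl ethers, which should leave the C–C bonds of the diarylmethine carbon and the non-benzylic tertiary carbinols intact.

Compound list

1 | 2-bromo-5-hydroxy-4-methoxybenzaldehyde | COc1cc(Br)c(cc1O)C=O | starting material
2 | 5-(benzyloxy)-2-bromo-4-methoxybenzaldehyde | COc1cc(Br)c(cc1OCc1ccccc1)C=O | intermediate
3 | methyl (2E)-3-[5-(benzyloxy)-2-bromo-4-methoxyphenyl]prop-2-enoate | COc1cc(Br)c(cc1OCc1ccccc1)/C=C/C(=O)OC | intermediate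
4 | 3-chloro-2-(chloromethyl)prop-1-ene | C=C(CCl)CCl | starting material
5 | ({[2-(chloromethyl)prop-2-en-1-yl]oxy}methyl)benzene | C=C(CCl)COCc1ccccc1 | intermediate
6 | 2-{2-[(benzyloxy)methyl]prop-2-en-1-yl}-4,4,5,5-tetramethyl-1,3,2-dioxaborolane | C=C(CB1OC(C)(C)C(C)(C)O1)COCc1ccccc1 | intermediate
7 | methyl (2E)-3-[5-(benzyloxy)-2-{2-[(benzyloxy)methyl]prop-2-en-1-yl}-4-methoxyphenyl]prop-2-enoate | COc1cc(CC(=C)COCc2ccccc2)c(cc1OCc1ccccc1)/C=C/C(=O)OC | intermediate
8 | 5-bromo-2-hydroxy-3-methoxybenzaldehyde | COc1cc(Br)cc(C=O)c1O | starting material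
9 | 5-bromo-2-hydroxy-3-methoxyphenyl formate (not isolated) | COc1cc(Br)cc(OC=O)c1O | intermediate
10 | 5-bromo-3-methoxybenzene-1,2-diol | COc1cc(Br)cc(O)c1O | intermediate
11 | 1,2-bis(benzyloxy)-5-bromo-3-methoxybenzene | COc1cc(Br)cc(OCc2ccccc2)c1OCc1ccccc1 | intermediate
12 | 2-[3,4-bis(benzyloxy)-5-methoxyphenyl]-4,4,5,5-tetramethyl-1,3,2-dioxaborolane | COc1cc(B2OC(C)(C)C(C)(C)O2)cc(OCc2ccccc2)c1OCc1ccccc1 | intermediate
13 | methyl (3S)-3-[5-(benzyloxy)-2-{2-[(benzyloxy)methyl]prop-2-en-1-yl}-4-methoxyphenyl]-3-[3,4-bis(benzyloxy)-5-methoxyphenyl]propanoate | COc1cc(CC(=C)COCc2ccccc2)c(cc1OCc1ccccc1)[C@H](c1cc(OCc2ccccc2)c(OCc2ccccc2)c(OC)c1)CC(=O)OC | intermediate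
14 | (3S)-3-[5-(benzyloxy)-2-{2-[(benzyloxy)methyl]prop-2-en-1-yl}-4-methoxyphenyl]-3-[3,4-bis(benzyloxy)-5-methoxyphenyl]propanoic acid | COc1cc(CC(=C)COCc2ccccc2)c(cc1OCc1ccccc1)[C@H](c1cc(OCc2ccccc2)c(OCc2ccccc2)c(OC)c1)CC(=O)O | intermediate
15 | (3S)-3-{5-(benzyloxy)-2-[3-(benzyloxy)-2-hydroxy-2-(hydroxymethyl)propyl]-4-methoxyphenyl}-3-[3,4-bis(benzyloxy)-5-methoxyphenyl]propanoic acid, both epimers at the new carbinol carbon (not isolated) | COc1cc(CC(O)(CO)COCc2ccccc2)c(cc1OCc1ccccc1)[C@H](c1cc(OCc2ccccc2)c(OCc2ccccc2)c(OC)c1)CC(=O)O | intermediate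
16 | (3S)-3-{5-(benzyloxy)-2-[3-(benzyloxy)-2-oxopropyl]-4-methoxyphenyl}-3-[3,4-bis(benzyloxy)-5-methoxyphenyl]propanoic acid | COc1cc(CC(=O)COCc2ccccc2)c(cc1OCc1ccccc1)[C@H](c1cc(OCc2ccccc2)c(OCc2ccccc2)c(OC)c1)CC(=O)O | intermediate
17 | mixed carboxylic–p-toluenesulfonic anhydride of 16 (not isolated) | COc1cc(CC(=O)COCc2ccccc2)c(cc1OCc1ccccc1)[C@H](c1cc(OCc2ccccc2)c(OCc2ccccc2)c(OC)c1)CC(=O)OS(=O)(=O)c1ccc(C)cc1 | intermediate
18 | zwitterionic enolate of the N-acyl-4-(pyrrolidin-1-yl)pyridinium ion derived from 16, C2=C(O−)–N+ (not isolated) | COc1cc(CC(=O)COCc2ccccc2)c(cc1OCc1ccccc1)[C@H](c1cc(OCc2ccccc2)c(OCc2ccccc2)c(OC)c1)C=C([O-])[n+]1ccc(cc1)N1CCCC1 | intermediate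
19 | (1S,2R,3S)-configured cis-fused β-lactone of 7-(benzyloxy)-1-[3,4-bis(benzyloxy)-5-methoxyphenyl]-3-[(benzyloxy)methyl]-3-hydroxy-6-methoxy-1,2,3,4-tetrahydronaphthalene-2-carboxylic acid | COc1cc2c(cc1OCc1ccccc1)[C@H](c1cc(OCc3ccccc3)c(OCc3ccccc3)c(OC)c1)[C@H]3C(=O)O[C@@]3(COCc1ccccc1)C2 | intermediate
20 | potassium enolate of β-lactone 19 (not isolated) | COc1cc2c(cc1OCc1ccccc1)[C@H](c1cc(OCc3ccccc3)c(OCc3ccccc3)c(OC)c1)C3=C([O-])O[C@@]3(COCc1ccccc1)C2.[K+] | intermediate
21 | (1S,2S,3R)-configured cis-fused β-lactone of 7-(benzyloxy)-1-[3,4-bis(benzyloxy)-5-methoxyphenyl]-3-[(benzyloxy)methyl]-2,3-dihydroxy-6-methoxy-1,2,3,4-tetrahydronaphthalene-2-carboxylic acid | COc1cc2c(cc1OCc1ccccc1)[C@H](c1cc(OCc3ccccc3)c(OCc3ccccc3)c(OC)c1)[C@@]3(O)C(=O)O[C@@]3(COCc1ccccc1)C2 | intermediate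
22 | (1S,2S,3R)-7-(benzyloxy)-1-[3,4-bis(benzyloxy)-5-methoxyphenyl]-3-[(benzyloxy)methyl]-2,3-dihydroxy-6-methoxy-1,2,3,4-tetrahydronaphthalene-2-carboxylic acid | COc1cc2c(cc1OCc1ccccc1)[C@H](c1cc(OCc3ccccc3)c(OCc3ccccc3)c(OC)c1)[C@@](O)(C(=O)O)[C@](O)(COCc1ccccc1)C2 | intermediate
23 | plicatic acid, (1S,2S,3R)-1-(3,4-dihydroxy-5-methoxyphenyl)-2,3,7-trihydroxy-3-(hydroxymethyl)-6-methoxy-1,2,3,4-tetrahydronaphthalene-2-carboxylic acid | COc1cc2c(cc1O)[C@H](c1cc(O)c(O)c(OC)c1)[C@@](O)(C(=O)O)[C@](O)(CO)C2 | target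

Total step count: 15. Longest linear sequence: 10 steps (steps 1, 2, 5 and 9–15; the branches through steps 3–4 and 6–8 are equally long when counted through to the target).

Steps most likely to fail

Step 12. The benzylic ketone may enolise and be C-acylated by the acylpyridinium ion (Claisen-type closure to a β-diketone), or the activated acid may oligomerise faster than the hindered aldol addition takes place. The fallback makes the C2–C3 bond by an intramolecular Reformatsky reaction and sets out from ester 13. LDA in THF at −78 °C followed by CBr4 should give the α-bromo ester F1 (both C2 epimers). OsO4/NaIO4/2,6-lutidine cleaves its alkene to the bromo keto ester F2. Activated Zn dust (TMSCl, THF, 40 °C) generates the zinc ester enolate regiospecifically beside the ketone and should close the ring to the cis β-hydroxy ester F3 through a zinc-bridged chair transition state, under the same A(1,3) control from C1. Me3SnOH (1,2-dichloroethane, 80 °C) hydrolyses the ester without retro-aldol cleavage to the β-hydroxy acid F4. PhSO2Cl in pyridine at 0 °C lactonises F4 by carboxyl activation, with retention at C3, and the route is rejoined at β-lactone 19.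

Step 13. Deprotonation at the hindered ring-fusion carbon may be slow, so that the amide base opens the strained lactone instead, or the enolate may fragment by β-elimination before it is oxidised. The fallback installs the C2 oxygen before the ring is closed and sets out from ester 13. KHMDS followed by 2-(phenylsulfonyl)-3-phenyloxaziridine gives the α-hydroxy ester F5 (both C2 epimers; this centre is made planar again later). BnBr/Ag2O gives the benzyl ether F6, LiOH gives the acid F7, and OsO4/NaIO4 gives the keto acid F8. The aldol lactonisation under the conditions of step 12, now through an α-benzyloxy ammonium enolate with the same ring constraints, should give the α-benzyloxy β-lactone F9. LiOH opens it to the hydroxy acid F10, and hydrogenolysis of its five benzyl ethers (H2, Pd/C) gives plicatic acid directly, so the route is rejoined at 23.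

Step 9. Insertion of the electron-rich, ortho-substituted cinnamate may be slower than protodeboronation of 12, or the facial selectivity may be insufficient. The fallback sets C1 by an auxiliary-controlled cuprate addition and sets out from enoate 7. LiOH gives the cinnamic acid F11. PivCl/Et3N followed by (R)-4-phenyl-1,3-oxazolidin-2-one and LiCl gives the imide F12. The aryl Grignard reagent F13, made from bromide 11 and Mg in THF, should add with CuBr·SMe2 at −40 °C to the chelated s-cis imide on the face remote from the auxiliary phenyl group, giving the (3S)-adduct F14. LiOH/H2O2 removes the auxiliary, and the route is rejoined at acid 14.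

Further compounds

F1 | step 12 | methyl (3S)-3-[5-(benzyloxy)-2-{2-[(benzyloxy)methyl]prop-2-en-1-yl}-4-methoxyphenyl]-3-[3,4-bis(benzyloxy)-5-methoxyphenyl]-2-bromopropanoate (both C2 epimers) | COc1cc(CC(=C)COCc2ccccc2)c(cc1OCc1ccccc1)[C@H](c1cc(OCc2ccccc2)c(OCc2ccccc2)c(OC)c1)C(Br)C(=O)OC
F2 | step 12 | methyl (3S)-3-{5-(benzyloxy)-2-[3-(benzyloxy)-2-oxopropyl]-4-methoxyphenyl}-3-[3,4-bis(benzyloxy)-5-methoxyphenyl]-2-bromopropanoate (both C2 epimers) | COc1cc(CC(=O)COCc2ccccc2)c(cc1OCc1ccccc1)[C@H](c1cc(OCc2ccccc2)c(OCc2ccccc2)c(OC)c1)C(Br)C(=O)OC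
F3 | step 12 | methyl (1S,2R,3S)-7-(benzyloxy)-1-[3,4-bis(benzyloxy)-5-methoxyphenyl]-3-[(benzyloxy)methyl]-3-hydroxy-6-methoxy-1,2,3,4-tetrahydronaphthalene-2-carboxylate | COc1cc2c(cc1OCc1ccccc1)[C@H](c1cc(OCc3ccccc3)c(OCc3ccccc3)c(OC)c1)[C@@H](C(=O)OC)[C@](O)(COCc1ccccc1)C2
F4 | step 12 | (1S,2R,3S)-7-(benzyloxy)-1-[3,4-bis(benzyloxy)-5-methoxyphenyl]-3-[(benzyloxy)methyl]-3-hydroxy-6-methoxy-1,2,3,4-tetrahydronaphthalene-2-carboxylic acid | COc1cc2c(cc1OCc1ccccc1)[C@H](c1cc(OCc3ccccc3)c(OCc3ccccc3)c(OC)c1)[C@@H](C(=O)O)[C@](O)(COCc1ccccc1)C2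
F5 | step 13 | methyl (3S)-3-[5-(benzyloxy)-2-{2-[(benzyloxy)methyl]prop-2-en-1-yl}-4-methoxyphenyl]-3-[3,4-bis(benzyloxy)-5-methoxyphenyl]-2-hydroxypropanoate (both C2 epimers) | COc1cc(CC(=C)COCc2ccccc2)c(cc1OCc1ccccc1)[C@H](c1cc(OCc2ccccc2)c(OCc2ccccc2)c(OC)c1)C(O)C(=O)OC
F6 | step 13 | methyl (3S)-2-(benzyloxy)-3-[5-(benzyloxy)-2-{2-[(benzyloxy)methyl]prop-2-en-1-yl}-4-methoxyphenyl]-3-[3,4-bis(benzyloxy)-5-methoxyphenyl]propanoate (both C2 epimers) | COc1cc(CC(=C)COCc2ccccc2)c(cc1OCc1ccccc1)[C@H](c1cc(OCc2ccccc2)c(OCc2ccccc2)c(OC)c1)C(OCc1ccccc1)C(=O)OC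
F7 | step 13 | (3S)-2-(benzyloxy)-3-[5-(benzyloxy)-2-{2-[(benzyloxy)methyl]prop-2-en-1-yl}-4-methoxyphenyl]-3-[3,4-bis(benzyloxy)-5-methoxyphenyl]propanoic acid (both C2 epimers) | COc1cc(CC(=C)COCc2ccccc2)c(cc1OCc1ccccc1)[C@H](c1cc(OCc2ccccc2)c(OCc2ccccc2)c(OC)c1)C(OCc1ccccc1)C(=O)O
F8 | step 13 | (3S)-2-(benzyloxy)-3-{5-(benzyloxy)-2-[3-(benzyloxy)-2-oxopropyl]-4-methoxyphenyl}-3-[3,4-bis(benzyloxy)-5-methoxyphenyl]propanoic acid (both C2 epimers) | COc1cc(CC(=O)COCc2ccccc2)c(cc1OCc1ccccc1)[C@H](c1cc(OCc2ccccc2)c(OCc2ccccc2)c(OC)c1)C(OCc1ccccc1)C(=O)O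
F9 | step 13 | (1S,2S,3R)-configured cis-fused β-lactone of 2,7-bis(benzyloxy)-1-[3,4-bis(benzyloxy)-5-methoxyphenyl]-3-[(benzyloxy)methyl]-3-hydroxy-6-methoxy-1,2,3,4-tetrahydronaphthalene-2-carboxylic acid | COc1cc2c(cc1OCc1ccccc1)[C@H](c1cc(OCc3ccccc3)c(OCc3ccccc3)c(OC)c1)[C@@]3(OCc1ccccc1)C(=O)O[C@@]3(COCc1ccccc1)C2
F10 | step 13 | (1S,2S,3R)-2,7-bis(benzyloxy)-1-[3,4-bis(benzyloxy)-5-methoxyphenyl]-3-[(benzyloxy)methyl]-3-hydroxy-6-methoxy-1,2,3,4-tetrahydronaphthalene-2-carboxylic acid | COc1cc2c(cc1OCc1ccccc1)[C@H](c1cc(OCc3ccccc3)c(OCc3ccccc3)c(OC)c1)[C@@](OCc1ccccc1)(C(=O)O)[C@](O)(COCc1ccccc1)C2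
F11 | step 9 | (2E)-3-[5-(benzyloxy)-2-{2-[(benzyloxy)methyl]prop-2-en-1-yl}-4-methoxyphenyl]prop-2-enoic acid | COc1cc(CC(=C)COCc2ccccc2)c(cc1OCc1ccccc1)/C=C/C(=O)O
F12 | step 9 | (4R)-3-{(2E)-3-[5-(benzyloxy)-2-{2-[(benzyloxy)methyl]prop-2-en-1-yl}-4-methoxyphenyl]prop-2-enoyl}-4-phenyl-1,3-oxazolidin-2-one | COc1cc(CC(=C)COCc2ccccc2)c(cc1OCc1ccccc1)/C=C/C(=O)N1C(=O)OC[C@H]1c1ccccc1
F13 | step 9 | [3,4-bis(benzyloxy)-5-methoxyphenyl]magnesium bromide | COc1cc([Mg]Br)cc(OCc2ccccc2)c1OCc1ccccc1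
F14 | step 9 | (4R)-3-{(3S)-3-[5-(benzyloxy)-2-{2-[(benzyloxy)methyl]prop-2-en-1-yl}-4-methoxyphenyl]-3-[3,4-bis(benzyloxy)-5-methoxyphenyl]propanoyl}-4-phenyl-1,3-oxazolidin-2-one | COc1cc(CC(=C)COCc2ccccc2)c(cc1OCc1ccccc1)[C@H](c1cc(OCc2ccccc2)c(OCc2ccccc2)c(OC)c1)CC(=O)N1C(=O)OC[C@H]1c1ccccc1
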